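The route rests on cutting two bonds of the cyclobutane so that the fifteen skeletal carbons become one farnesoic acid chain. The feature exploited is that the cyclobutane CH bearing the CMe2 carbon lies 1,3 across the four-membered ring from the quaternary C-CH3 and can therefore be a ketene carbonyl carbon. An intramolecular crossed [2+2] of a vinylketene with the trisubstituted C6=C7 alkene forms the cyclobutanone (C1-C2-C7-C6) and the six-membered ring of a 2-methylenebicyclo[3.1.1]heptan-6-one in one operation. Its precursor is an open-chain (2E,6E) acid with silyloxy groups at C5 and C8 and an isopropenyl ketone at C10; a reductive aldol (C11 to C1) later closes the seven-membered ring.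

Key step: step 8

Locants: C1 to C12 are those of the open-chain acid 12 (C1 carboxyl carbon, C12 terminal methylene) and are kept for the ring compounds; tricycles are named as tricyclo[5.4.0.0(2,8)]undecanes with ring atoms 1 to 11 = C6, C7, C8, C9, C10, C11, C1, C2, C3, C4, C5.
Assumption: (−)-Ipc2BCl and the (S,S)-bisphosphoramide are taken to be the antipodes that give Re-face addition in step 1 and Si-face addition in step 5; should either sense be the reverse, the mirror-image reagent is used.

Step 1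
Reactants: 1 3-methylbut-3-en-2-one; 2 (E)-4,4-dimethoxy-2-methylbut-2-enal
Product: 4 (5R,6E)-5-hydroxy-8,8-dimethoxy-2,6-dimethylocta-1,6-dien-3-one, via boron dienolate 3 (not isolated)
Conditions: (−)-Ipc2BCl, Et3N, Et2O, −78 °C; then 2, −78 to −20 °C; MeOH, pH 7 buffer, H2O2, 0 °C
Reagents that add atoms: none
Why: Boron aldol of a methyl ketone with chiral Ipc ligands: only the methyl group of 1 can be enolised, dienolate 3 should add through a cyclic transition state to the Re face of the enal (reagent control) and set C8 as R, and any shortfall in enantiopurity should be removed at step 5, where the minor enantiomer is carried into a separable diastereomer.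

Step 2
Reactants: 4 (5R,6E)-5-hydroxy-8,8-dimethoxy-2,6-dimethylocta-1,6-dien-3-one
Product: 5 (5R,6E)-8,8-dimethoxy-2,6-dimethyl-5-(triethylsilyloxy)octa-1,6-dien-3-one
Conditions: TESOTf (1.1 equiv), 2,6-lutidine, CH2Cl2, −78 °C
Reagents that add atoms: triethylsilyl triflate (TESOTf), CC[Si](CC)(CC)OS(=O)(=O)C(F)(F)F
Why: Silyl ether formation with a triflate and a hindered pyridine at low temperature avoids nucleophilic amines that would add to the isopropenyl ketone and blocks oxa-Michael closure of the β-hydroxy enone; TES is chosen so that it can later be removed beside a TBS group.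

Step 3
Reactants: 5 (5R,6E)-8,8-dimethoxy-2,6-dimethyl-5-(triethylsilyloxy)octa-1,6-dien-3-one
Product: 6 (2E,4R)-3,7-dimethyl-6-oxo-4-(triethylsilyloxy)octa-2,7-dienal
Conditions: PPTS (cat.), acetone–H2O (10:1), 0 °C to rt
Reagents that add atoms: water, O
Why: Acid-catalysed acetal hydrolysis: the conjugated dimethyl acetal ionises to an allyl-stabilised oxocarbenium ion far faster than a secondary TES ether is cleaved in aqueous acetone, and the E geometry is retained.

Step 4
Reactants: 7 methyl 3-methylbut-2-enoate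
Product: 9 tert-butyl[(1-methoxy-3-methylbuta-1,3-dien-1-yl)oxy]dimethylsilane, via lithium dienolate 8 (not isolated)
Conditions: LDA, THF, −78 °C; TBSCl, DMPU, −78 °C to rt
Reagents that add atoms: tert-butyldimethylsilyl chloride (TBSCl), CC(C)(C)[Si](C)(C)Cl
Why: Kinetic γ-deprotonation of the enoate and O-silylation give the cross-conjugated silyl ketene acetal (silyl dienolate formation); the TBS derivative is used because it is stable toward SiCl4 and can be distilled, and its ketene acetal geometry is immaterial.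

Step 5
Reactants: 6 (2E,4R)-3,7-dimethyl-6-oxo-4-(triethylsilyloxy)octa-2,7-dienal; 9 tert-butyl[(1-methoxy-3-methylbuta-1,3-dien-1-yl)oxy]dimethylsilane
Product: 10 methyl (2E,5S,6E,8R)-5-hydroxy-3,7,11-trimethyl-10-oxo-8-(triethylsilyloxy)dodeca-2,6,11-trienoate
Conditions: SiCl4 (1.1 equiv), (S,S)-1,1'-binaphthyl-2,2'-diamine-derived bisphosphoramide (5 mol %), iPr2NEt (cat.), CH2Cl2, −78 °C; aq. NaHCO3
Reagents that add atoms: none
Why: Vinylogous Mukaiyama aldol under chiral Lewis base-activated SiCl4: the bulky cationic silicon–aldehyde complex is attacked at the remote γ carbon of 9, the catalyst should direct addition to the Si face and set C5 as S independently of the distant C8 centre, the new enoate should be E, and the ketone is not activated at −78 °C.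

Step 6
Reactants: 10 methyl (2E,5S,6E,8R)-5-hydroxy-3,7,11-trimethyl-10-oxo-8-(triethylsilyloxy)dodeca-2,6,11-trienoate
Product: 11 methyl (2E,5S,6E,8R)-5-(tert-butyldimethylsilyloxy)-3,7,11-trimethyl-10-oxo-8-(triethylsilyloxy)dodeca-2,6,11-trienoate
Conditions: TBSOTf, 2,6-lutidine, CH2Cl2, −78 °C
Reagents that add atoms: tert-butyldimethylsilyl triflate (TBSOTf), CC(C)(C)[Si](C)(C)OS(=O)(=O)C(F)(F)F
Why: Standard silyl ether formation; a silyl ether is the least deactivating protection for the allylic oxygen, and the bulky TBS group is the A1,3 control element of step 8.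

Step 7
Reactants: 11 methyl (2E,5S,6E,8R)-5-(tert-butyldimethylsilyloxy)-3,7,11-trimethyl-10-oxo-8-(triethylsilyloxy)dodeca-2,6,11-trienoate
Product: 12 (2E,5S,6E,8R)-5-(tert-butyldimethylsilyloxy)-3,7,11-trimethyl-10-oxo-8-(triethylsilyloxy)dodeca-2,6,11-trienoic acid
Conditions: Me3SnOH, 1,2-dichloroethane, 70 °C; brief cold dilute aq. HCl wash
Reagents that add atoms: trimethyltin hydroxide (Me3SnOH), C[Sn](C)(C)O
Why: Me3SnOH cleaves methyl esters under near-neutral conditions through a tin carboxylate, which should spare the enone, the β-silyloxy ketone (no E1cB loss) and both silyl ethers.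

Step 8
Reactants: 12 (2E,5S,6E,8R)-5-(tert-butyldimethylsilyloxy)-3,7,11-trimethyl-10-oxo-8-(triethylsilyloxy)dodeca-2,6,11-trienoic acid
Product: 15 (1R,4S,5R,7R)-4-(tert-butyldimethylsilyloxy)-7-methyl-2-methylidene-7-[(1R)-4-methyl-3-oxo-1-(triethylsilyloxy)pent-4-en-1-yl]bicyclo[3.1.1]heptan-6-one, via acid chloride 13 (not isolated), via vinylketene 14 (not isolated)
Conditions: 1-chloro-N,N,2-trimethylprop-1-en-1-amine (1.2 equiv), CH2Cl2, 0 °C to rt; then slow addition (syringe pump) to Et3N (5 equiv), toluene, 110 °C, final concentration ca. 2 mM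
Reagents that add atoms: none
Why: The chloroenamine gives acid chloride 13 under neutral conditions and Et3N removes HCl through the C3 methyl cis to the carbonyl, so that vinylketene 14 forms at high dilution; its electrophilic C1 attacks C6 of the trisubstituted alkene while positive charge builds on tertiary C7, which collapses onto C2 in an asynchronous [2+2] that is suprafacial on the alkene. This is the intramolecular vinylketene–alkene crossed cycloaddition known for geranoyl and farnesoyl chlorides (chrysanthenone and bergamotene series), here applied to a chain with silyloxy groups on both allylic carbons. The six-membered ring (C1-C2-C3-C4-C5-C6) closes in the 6-exo mode through the C1–C6 bond and the four-membered ring (C1-C2-C7-C6) through the C2–C7 bond, the crossed rather than fused sense following from the alkene substitution (tertiary versus secondary cation). The bridgeheads C2 and C6 are set by the C5 silyloxy carbinol: A1,3 strain with the cis C7 methyl keeps H5 in the alkene plane, the three-atom tether leaves from one face and the OTBS group lies on the other, so the ketene adds anti to OTBS, which ends on the side of the carbonyl bridge; C7 follows from the E geometry (methyl syn to the three-carbon bridge, oxygenated chain anti), and C8 is carried through unchanged. The step needs facial selectivity on the alkene (secured by that A1,3 bias), crossed regioselectivity (secured by the alkene substitution) and chemoselectivity over ketene dimerisation and β-elimination (slow addition at high dilution, neutral acid chloride formation, silyl ethers as the least deactivating protection).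

Step 9
Reactants: 15 (1R,4S,5R,7R)-4-(tert-butyldimethylsilyloxy)-7-methyl-2-methylidene-7-[(1R)-4-methyl-3-oxo-1-(triethylsilyloxy)pent-4-en-1-yl]bicyclo[3.1.1]heptan-6-one
Product: 18 (1R,2R,3R,7R,8R,11S)-11-(tert-butyldimethylsilyloxy)-3,7-dihydroxy-2,6,6-trimethyl-9-methylidenetricyclo[5.4.0.0(2,8)]undecan-5-one, via copper enolate 16 (not isolated), via TES-protected aldol 17 (not isolated)
Conditions: [(Ph3P)CuH]6 (1.2 equiv hydride), toluene, −40 to 0 °C; then 0.5 M aq. HCl, THF, 0 °C
Reagents that add atoms: none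
Why: Copper hydride reductive aldol cyclisation: hydride adds to the unhindered terminal CH2 (C12) of the 2-substituted enone, and the tetrasubstituted monovalent copper enolate 16 adds through C11 to the strained, non-enolisable cyclobutanone carbon C1 in a 7-(enolendo)-exo-trig closure; C1 is set by the ring because the chain on C7 can reach only the carbonyl face anti to the three-carbon bridge, and brief cold dilute acid in the work-up removes the TES group while leaving the TBS ether and the exocyclic alkene.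

Step 10
Reactants: 18 (1R,2R,3R,7R,8R,11S)-11-(tert-butyldimethylsilyloxy)-3,7-dihydroxy-2,6,6-trimethyl-9-methylidenetricyclo[5.4.0.0(2,8)]undecan-5-one; 19 (E)-2-methylbut-2-enal
Product: 21 (1R,2R,3R,5R,7R,8R,11S)-11-(tert-butyldimethylsilyloxy)-5,7-dihydroxy-2,6,6-trimethyl-9-methylidenetricyclo[5.4.0.0(2,8)]undecan-3-yl (2E)-2-methylbut-2-enoate, via samarium-bound hemiacetal 20 (not isolated)
Conditions: SmI2 (0.3 equiv) premixed with 19 (6 equiv), THF, −10 °C; then 18
Reagents that add atoms: none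
Why: Evans–Tishchenko reduction: the trivalent samarium alkoxide formed from SmI2 (divalent samarium) and 19 binds the C8 hydroxyl and the C10 ketone, the aldehyde adds to O8 and its formyl hydrogen is passed intramolecularly to the ketone face syn to O8, so the tiglate stays on O8 and the new C10 carbinol is 1,3-anti (R); the tertiary C1 hydroxyl is antiperiplanar to C10 across C1–C11 and cannot deliver hydride, and the product can no longer undergo retro-aldol cleavage.

Step 11
Reactants: 21 (1R,2R,3R,5R,7R,8R,11S)-11-(tert-butyldimethylsilyloxy)-5,7-dihydroxy-2,6,6-trimethyl-9-methylidenetricyclo[5.4.0.0(2,8)]undecan-3-yl (2E)-2-methylbut-2-enoate; 22 3-methylbutanoyl chloride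
Product: 23 (1R,2R,3R,5R,7R,8R,11S)-11-(tert-butyldimethylsilyloxy)-7-hydroxy-2,6,6-trimethyl-9-methylidene-5-(3-methylbutanoyloxy)tricyclo[5.4.0.0(2,8)]undecan-3-yl (2E)-2-methylbut-2-enoate
Conditions: pyridine, DMAP (cat.), CH2Cl2, 0 °C to rt
Reagents that add atoms: none
Why: DMAP-catalysed acylation of the secondary neopentyl alcohol; the tertiary cyclobutanol should not react under these conditions, and the 1,3-anti disposition across the seven-membered ring disfavours tiglate migration.

Step 12
Reactants: 23 (1R,2R,3R,5R,7R,8R,11S)-11-(tert-butyldimethylsilyloxy)-7-hydroxy-2,6,6-trimethyl-9-methylidene-5-(3-methylbutanoyloxy)tricyclo[5.4.0.0(2,8)]undecan-3-yl (2E)-2-methylbut-2-enoate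
Product: 24 methyl (1R,2R,3R,5R,7R,8R,11S)-11-(tert-butyldimethylsilyloxy)-2,6,6-trimethyl-9-methylidene-5-(3-methylbutanoyloxy)-3-[(2E)-2-methylbut-2-enoyloxy]tricyclo[5.4.0.0(2,8)]undecan-7-yl oxalate
Conditions: ClC(O)CO2Me, DMAP, pyridine, CH2Cl2, 0 to 40 °C
Reagents that add atoms: methyl chlorooxoacetate, COC(=O)C(=O)Cl
Why: The small, highly electrophilic chlorooxoacetate with DMAP acylates the hindered tertiary alcohol without alkoxide formation, which would risk strain-driven opening of the cyclobutanol toward the allylic C2.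

Step 13
Reactants: 24 methyl (1R,2R,3R,5R,7R,8R,11S)-11-(tert-butyldimethylsilyloxy)-2,6,6-trimethyl-9-methylidene-5-(3-methylbutanoyloxy)-3-[(2E)-2-methylbut-2-enoyloxy]tricyclo[5.4.0.0(2,8)]undecan-7-yl oxalate
Product: 25 (1R,2R,3R,5R,7S,8R,11S)-11-(tert-butyldimethylsilyloxy)-2,6,6-trimethyl-9-methylidene-5-(3-methylbutanoyloxy)tricyclo[5.4.0.0(2,8)]undecan-3-yl (2E)-2-methylbut-2-enoate
Conditions: Bu3SnH, AIBN (cat.), toluene, 110 °C, slow addition
Reagents that add atoms: none
Why: Radical deoxygenation of a tertiary oxalate (Barton–McCombie type): the stannyl radical fragments the oxalate to the tertiary C1 radical, which takes hydrogen from Bu3SnH on its only open face, syn to the three-carbon bridge, so C1 (S) is fixed by the ring; opening of the cyclobutyl radical and addition to the tiglate should be slower than hydrogen transfer.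

Step 14
Reactants: 25 (1R,2R,3R,5R,7S,8R,11S)-11-(tert-butyldimethylsilyloxy)-2,6,6-trimethyl-9-methylidene-5-(3-methylbutanoyloxy)tricyclo[5.4.0.0(2,8)]undecan-3-yl (2E)-2-methylbut-2-enoate
Product: 26 (1R,2R,3R,5R,7S,8R,11S)-11-hydroxy-2,6,6-trimethyl-9-methylidene-5-(3-methylbutanoyloxy)tricyclo[5.4.0.0(2,8)]undecan-3-yl (2E)-2-methylbut-2-enoate
Conditions: HF·pyridine, pyridine, THF, 0 °C to rt
Reagents that add atoms: none
Why: Buffered acidic fluoride removes the secondary TBS ether without touching the two esters or the alkenes (silyl ether cleavage).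

Step 15
Reactants: 26 (1R,2R,3R,5R,7S,8R,11S)-11-hydroxy-2,6,6-trimethyl-9-methylidene-5-(3-methylbutanoyloxy)tricyclo[5.4.0.0(2,8)]undecan-3-yl (2E)-2-methylbut-2-enoate
Product: 28 (1R,2R,3R,5R,7S,8R)-2,6,6,9-tetramethyl-5-(3-methylbutanoyloxy)-11-oxotricyclo[5.4.0.0(2,8)]undec-9-en-3-yl (2E)-2-methylbut-2-enoate, via β,γ-unsaturated ketone 27 (not isolated)
Conditions: DMP, CH2Cl2, 0 °C to rt; then DBU (3 equiv), rt
Reagents that add atoms: none
Why: Dess–Martin oxidation gives the β,γ-unsaturated ketone 27, whose doubly activated C4 hydrogens let DBU move the exocyclic alkene into conjugation (deconjugated to conjugated enone isomerisation); the other α carbon is a bridgehead, so no stereocentre can epimerise, no ester can be lost by β-elimination, and any endocyclic alkene isomer formed earlier converges on the same enone.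

Compound list
1 | 3-methylbut-3-en-2-one | CC(=O)C(C)=C | starting material
2 | (E)-4,4-dimethoxy-2-methylbut-2-enal | O=C/C(C)=C/C(OC)OC | starting material
3 | (−)-diisopinocampheylboron dienolate of 1, 2-(diisopinocampheylboryloxy)-3-methylbuta-1,3-diene | C=C(C)C(=C)OB([C@@H]1C[C@@H]2C[C@H]([C@H]1C)C2(C)C)[C@@H]1C[C@@H]2C[C@H]([C@H]1C)C2(C)C | intermediate
4 | (5R,6E)-5-hydroxy-8,8-dimethoxy-2,6-dimethylocta-1,6-dien-3-one | C=C(C)C(=O)C[C@@H](O)/C(C)=C/C(OC)OC | intermediate
5 | (5R,6E)-8,8-dimethoxy-2,6-dimethyl-5-(triethylsilyloxy)octa-1,6-dien-3-one | C=C(C)C(=O)C[C@@H](O[Si](CC)(CC)CC)/C(C)=C/C(OC)OC | intermediate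
6 | (2E,4R)-3,7-dimethyl-6-oxo-4-(triethylsilyloxy)octa-2,7-dienal | C=C(C)C(=O)C[C@@H](O[Si](CC)(CC)CC)/C(C)=C/C=O | intermediate
7 | methyl 3-methylbut-2-enoate | COC(=O)C=C(C)C | starting material
8 | lithium 1-methoxy-3-methylbuta-1,3-dien-1-olate (lithium dienolate of 7) | C=C(C)C=C(OC)O[Li] | intermediate
9 | tert-butyl[(1-methoxy-3-methylbuta-1,3-dien-1-yl)oxy]dimethylsilane (ketene acetal geometry not defined) | C=C(C)C=C(OC)O[Si](C)(C)C(C)(C)C | intermediate
10 | methyl (2E,5S,6E,8R)-5-hydroxy-3,7,11-trimethyl-10-oxo-8-(triethylsilyloxy)dodeca-2,6,11-trienoate | COC(=O)/C=C(\C)C[C@H](O)/C=C(\C)[C@H](O[Si](CC)(CC)CC)CC(=O)C(C)=C | intermediate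
11 | methyl (2E,5S,6E,8R)-5-(tert-butyldimethylsilyloxy)-3,7,11-trimethyl-10-oxo-8-(triethylsilyloxy)dodeca-2,6,11-trienoate | COC(=O)/C=C(\C)C[C@H](O[Si](C)(C)C(C)(C)C)/C=C(\C)[C@H](O[Si](CC)(CC)CC)CC(=O)C(C)=C | intermediate
12 | (2E,5S,6E,8R)-5-(tert-butyldimethylsilyloxy)-3,7,11-trimethyl-10-oxo-8-(triethylsilyloxy)dodeca-2,6,11-trienoic acid | OC(=O)/C=C(\C)C[C@H](O[Si](C)(C)C(C)(C)C)/C=C(\C)[C@H](O[Si](CC)(CC)CC)CC(=O)C(C)=C | intermediate
13 | (2E,5S,6E,8R)-5-(tert-butyldimethylsilyloxy)-3,7,11-trimethyl-10-oxo-8-(triethylsilyloxy)dodeca-2,6,11-trienoyl chloride | ClC(=O)/C=C(\C)C[C@H](O[Si](C)(C)C(C)(C)C)/C=C(\C)[C@H](O[Si](CC)(CC)CC)CC(=O)C(C)=C | intermediate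
14 | (5S,6E,8R)-5-(tert-butyldimethylsilyloxy)-7,11-dimethyl-3-methylidene-8-(triethylsilyloxy)dodeca-1,6,11-triene-1,10-dione (vinylketene) | O=C=CC(=C)C[C@H](O[Si](C)(C)C(C)(C)C)/C=C(\C)[C@H](O[Si](CC)(CC)CC)CC(=O)C(C)=C | intermediate
15 | (1R,4S,5R,7R)-4-(tert-butyldimethylsilyloxy)-7-methyl-2-methylidene-7-[(1R)-4-methyl-3-oxo-1-(triethylsilyloxy)pent-4-en-1-yl]bicyclo[3.1.1]heptan-6-one (OTBS on the side of the carbonyl bridge, C7 methyl syn to the three-carbon bridge) | C=C1C[C@H](O[Si](C)(C)C(C)(C)C)[C@@H]2C(=O)[C@H]1[C@@]2(C)[C@H](O[Si](CC)(CC)CC)CC(=O)C(C)=C | intermediate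
16 | monovalent copper enolate of the conjugate-reduced ketone of 15 (phosphine ligand omitted) | C=C1C[C@H](O[Si](C)(C)C(C)(C)C)[C@@H]2C(=O)[C@H]1[C@@]2(C)[C@H](O[Si](CC)(CC)CC)CC(O[Cu])=C(C)C | intermediate
17 | (1R,2R,3R,7R,8R,11S)-11-(tert-butyldimethylsilyloxy)-7-hydroxy-2,6,6-trimethyl-9-methylidene-3-(triethylsilyloxy)tricyclo[5.4.0.0(2,8)]undecan-5-one | C=C1C[C@H](O[Si](C)(C)C(C)(C)C)[C@@H]2[C@]3(O)[C@H]1[C@@]2(C)[C@H](O[Si](CC)(CC)CC)CC(=O)C3(C)C | intermediate
18 | (1R,2R,3R,7R,8R,11S)-11-(tert-butyldimethylsilyloxy)-3,7-dihydroxy-2,6,6-trimethyl-9-methylidenetricyclo[5.4.0.0(2,8)]undecan-5-one | C=C1C[C@H](O[Si](C)(C)C(C)(C)C)[C@@H]2[C@]3(O)[C@H]1[C@@]2(C)[C@H](O)CC(=O)C3(C)C | intermediate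
19 | (E)-2-methylbut-2-enal | C/C=C(\C)C=O | starting material
20 | hemiacetal of the C8 hydroxyl of 18 with 19 (samarium-bound; hemiacetal carbon not defined) | C=C1C[C@H](O[Si](C)(C)C(C)(C)C)[C@@H]2[C@]3(O)[C@H]1[C@@]2(C)[C@H](OC(O)/C(C)=C/C)CC(=O)C3(C)C | intermediate
21 | (1R,2R,3R,5R,7R,8R,11S)-11-(tert-butyldimethylsilyloxy)-5,7-dihydroxy-2,6,6-trimethyl-9-methylidenetricyclo[5.4.0.0(2,8)]undecan-3-yl (2E)-2-methylbut-2-enoate | C=C1C[C@H](O[Si](C)(C)C(C)(C)C)[C@@H]2[C@]3(O)[C@H]1[C@@]2(C)[C@H](OC(=O)/C(C)=C/C)C[C@@H](O)C3(C)C | intermediate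
22 | 3-methylbutanoyl chloride | CC(C)CC(=O)Cl | starting material
23 | (1R,2R,3R,5R,7R,8R,11S)-11-(tert-butyldimethylsilyloxy)-7-hydroxy-2,6,6-trimethyl-9-methylidene-5-(3-methylbutanoyloxy)tricyclo[5.4.0.0(2,8)]undecan-3-yl (2E)-2-methylbut-2-enoate | C=C1C[C@H](O[Si](C)(C)C(C)(C)C)[C@@H]2[C@]3(O)[C@H]1[C@@]2(C)[C@H](OC(=O)/C(C)=C/C)C[C@@H](OC(=O)CC(C)C)C3(C)C | intermediate
24 | methyl (1R,2R,3R,5R,7R,8R,11S)-11-(tert-butyldimethylsilyloxy)-2,6,6-trimethyl-9-methylidene-5-(3-methylbutanoyloxy)-3-[(2E)-2-methylbut-2-enoyloxy]tricyclo[5.4.0.0(2,8)]undecan-7-yl oxalate | C=C1C[C@H](O[Si](C)(C)C(C)(C)C)[C@@H]2[C@]3(OC(=O)C(=O)OC)[C@H]1[C@@]2(C)[C@H](OC(=O)/C(C)=C/C)C[C@@H](OC(=O)CC(C)C)C3(C)C | intermediate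
25 | (1R,2R,3R,5R,7S,8R,11S)-11-(tert-butyldimethylsilyloxy)-2,6,6-trimethyl-9-methylidene-5-(3-methylbutanoyloxy)tricyclo[5.4.0.0(2,8)]undecan-3-yl (2E)-2-methylbut-2-enoate | C=C1C[C@H](O[Si](C)(C)C(C)(C)C)[C@@H]2[C@@H]3[C@H]1[C@@]2(C)[C@H](OC(=O)/C(C)=C/C)C[C@@H](OC(=O)CC(C)C)C3(C)C | intermediate
26 | (1R,2R,3R,5R,7S,8R,11S)-11-hydroxy-2,6,6-trimethyl-9-methylidene-5-(3-methylbutanoyloxy)tricyclo[5.4.0.0(2,8)]undecan-3-yl (2E)-2-methylbut-2-enoate | C=C1C[C@H](O)[C@@H]2[C@@H]3[C@H]1[C@@]2(C)[C@H](OC(=O)/C(C)=C/C)C[C@@H](OC(=O)CC(C)C)C3(C)C | intermediate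
27 | (1R,2R,3R,5R,7S,8R)-2,6,6-trimethyl-9-methylidene-5-(3-methylbutanoyloxy)-11-oxotricyclo[5.4.0.0(2,8)]undecan-3-yl (2E)-2-methylbut-2-enoate | C=C1CC(=O)[C@@H]2[C@@H]3[C@H]1[C@@]2(C)[C@H](OC(=O)/C(C)=C/C)C[C@@H](OC(=O)CC(C)C)C3(C)C | intermediate
28 | (1R,2R,3R,5R,7S,8R)-2,6,6,9-tetramethyl-5-(3-methylbutanoyloxy)-11-oxotricyclo[5.4.0.0(2,8)]undec-9-en-3-yl (2E)-2-methylbut-2-enoate | C/C=C(\C)C(=O)O[C@@H]1C[C@@H](OC(=O)CC(C)C)C(C)(C)[C@@H]2[C@H]3C(=O)C=C(C)[C@@H]2[C@]31C | target

Total step count: 15. Longest linear sequence: 14 steps (steps 1 to 3 and 5 to 15, from 1 and 2 to 28); step 4 is a one-step branch.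

Steps most likely to fail

Step 8. The alkene, deactivated by two allylic silyloxy groups, may react too slowly, so that the vinylketene dimerises or the β-silyloxy ketone eliminates under hot amine. The fallback sets out from 12 and returns at 15 and uses the more electrophilic keteniminium analogue of the ketene. Acid chloride 13, made as in step 8, is treated at −78 °C with one equivalent of pyrrolidine and Et3N to give the pyrrolidine amide F1. Tf2O and 2,4,6-collidine in 1,2-dichloroethane convert F1, by O-triflation and loss of a C3-methyl proton, into the vinylketeniminium triflate F2. F2 should undergo the same crossed [2+2] at or below 60 °C, with the same A1,3 control, to the cyclobutaniminium triflate F3, and aqueous NaHCO3 hydrolyses F3 to 15.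

Step 12. Acylation of the tertiary cyclobutanol may fail for steric reasons, since the CMe2 carbon flanks it on one side and the C5 silyloxy group sits syn-1,3 to it on the other; this would also block step 13. The fallback sets out from 23 and returns at 26, replacing steps 12 to 14, and uses the neighbouring oxygen as the handle. HF·pyridine removes the TBS group to give the diol F4. 1,1'-Thiocarbonyldiimidazole and DMAP in hot toluene tie the syn C5 and C1 hydroxyls into the six-membered cyclic thionocarbonate F5. Bu3SnH and AIBN should then cleave the C1–O bond (tertiary radical) with hydrogen delivery as in step 13, and the stannyl thiocarbonate left on O5 loses carbonyl sulfide on aqueous KF work-up to give 26.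

Step 10. Hydride transfer may not take place because the conjugated, α-branched aldehyde adds poorly to the hindered C8 hydroxyl, or the samarium alkoxide may induce retro-aldol opening of the seven-membered ring. The fallback sets out from 18 and returns at 21: acylation first, then reduction under reagent control. Tiglic anhydride, pyridine and DMAP at 0 °C esterify only the secondary hydroxyl to give the keto tiglate F6. (S)-2-Methyl-CBS-oxazaborolidine with catecholborane at −78 °C (CBS reduction) should then reduce the ketone, which is flanked by a quaternary carbon and a CH2 group, to the (5R) carbinol 21 without hydroborating the exocyclic alkene.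

Further compounds
F1 | step 8 | 1-[(2E,5S,6E,8R)-5-(tert-butyldimethylsilyloxy)-3,7,11-trimethyl-10-oxo-8-(triethylsilyloxy)dodeca-2,6,11-trienoyl]pyrrolidine | O=C(N1CCCC1)/C=C(\C)C[C@H](O[Si](C)(C)C(C)(C)C)/C=C(\C)[C@H](O[Si](CC)(CC)CC)CC(=O)C(C)=C
F2 | step 8 | vinylketeniminium triflate derived from F1 (pyrrolidinium analogue of 14) | C=C(C=C=[N+]1CCCC1)C[C@H](O[Si](C)(C)C(C)(C)C)/C=C(\C)[C@H](O[Si](CC)(CC)CC)CC(=O)C(C)=C.[O-]S(=O)(=O)C(F)(F)F
F3 | step 8 | cyclobutaniminium triflate (pyrrolidinium analogue of 15 at C1) | C=C1C[C@H](O[Si](C)(C)C(C)(C)C)[C@@H]2C(=[N+]3CCCC3)[C@H]1[C@@]2(C)[C@H](O[Si](CC)(CC)CC)CC(=O)C(C)=C.[O-]S(=O)(=O)C(F)(F)F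
F4 | step 12 | (1R,2R,3R,5R,7R,8R,11S)-7,11-dihydroxy-2,6,6-trimethyl-9-methylidene-5-(3-methylbutanoyloxy)tricyclo[5.4.0.0(2,8)]undecan-3-yl (2E)-2-methylbut-2-enoate | C=C1C[C@H](O)[C@@H]2[C@]3(O)[C@H]1[C@@]2(C)[C@H](OC(=O)/C(C)=C/C)C[C@@H](OC(=O)CC(C)C)C3(C)C
F5 | step 12 | cyclic thionocarbonate of F4 bridging the C5 and C1 oxygens | C=C1C[C@H](OC(=S)O4)[C@@H]2[C@]34[C@H]1[C@@]2(C)[C@H](OC(=O)/C(C)=C/C)C[C@@H](OC(=O)CC(C)C)C3(C)C
F6 | step 10 | (1R,2R,3R,7R,8R,11S)-11-(tert-butyldimethylsilyloxy)-7-hydroxy-2,6,6-trimethyl-9-methylidene-5-oxotricyclo[5.4.0.0(2,8)]undecan-3-yl (2E)-2-methylbut-2-enoate | C=C1C[C@H](O[Si](C)(C)C(C)(C)C)[C@@H]2[C@]3(O)[C@H]1[C@@]2(C)[C@H](OC(=O)/C(C)=C/C)CC(=O)C3(C)C
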